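**Plan**
- Retrosynthesis: the two methoxymethyl (MOM) ethers are removed first, then ring C is opened at C3–C4 to an achiral aldehyde in which O1–C2 is carried as an aryl 1-arylvinyl ether (C2=C3).
- The enol ether comes from HCl loss out of a β-chloro ether. Its O1–C2 bond is cut to a ring A phenol and a ring B chlorohydrin. The prenyl C–C bonds (C6, C8, C5') and the C2–C3 bond (aldehyde + CH2Cl) are cut last.
- Enabling feature: C4 is a formyl carbon on ring A, flanked by the C5 hydroxyl and by O1. Its C–H bond lies across from the terminal carbon C3 of the enol ether O1–C2(=C3H2)–ring B, so adding C4–H across C2=C3 closes ring C and creates C2 in one event.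
- Ring A is symmetric about its C4a–C7 axis (O5 and O1, and the C6 and C8 prenyl groups, are equivalent), so etherifying either ortho hydroxyl gives the same compound.
- Forward order: ring A piece (2 steps) and ring B piece (4 steps) are joined through O1–C2, the racemic centre is erased by elimination, ring C is closed, and the MOM groups are removed.
- Stereochemistry: the single centre, C2 (S), is set by the chiral bisphosphine–rhodium catalyst during ring closure and is never exposed to base afterwards.

Key step: step 9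

Assumption: the DTBM-SEGPHOS antipode that delivers hydride to the face of C2 leading to (2S) is the one used.

**Route**

Step 1
Reactants: 1 2,4,6-trihydroxybenzaldehyde
Product: 3 2,4,6-trihydroxy-3,5-bis(3-methylbut-2-en-1-yl)benzaldehyde, via 3-prenyl-2,4,6-trihydroxybenzaldehyde 2 (not isolated)
Conditions: prenyl bromide (2.2 equiv), 10% aq. KOH, 0 °C to rt
Reagents that add atoms: 1-bromo-3-methylbut-2-ene (prenyl bromide), CC(C)=CCBr
Why: Twofold C-alkylation of the phloroglucinol-type phenoxide (acylphloroglucinol C-prenylation) goes to C3 and C5, the only unsubstituted, doubly oxygen-activated ring carbons, and water as solvent favours C- over O-alkylation.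

Step 2
Reactants: 3 2,4,6-trihydroxy-3,5-bis(3-methylbut-2-en-1-yl)benzaldehyde
Product: 4 2,6-dihydroxy-4-(methoxymethoxy)-3,5-bis(3-methylbut-2-en-1-yl)benzaldehyde
Conditions: MOMCl (1.0 equiv), K2CO3, acetone, 0 °C
Reagents that add atoms: chloromethyl methyl ether, COCCl
Why: Williamson-type ether formation should occur at the C4 hydroxyl, which is the most acidic (para to the formyl group) and, unlike the two ortho hydroxyls, is not tied to the carbonyl oxygen by hydrogen bonding.

Step 3
Reactants: 5 3-bromo-4,5-dihydroxybenzaldehyde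
Product: 6 3-bromo-5-hydroxy-4-methoxybenzaldehyde
Conditions: MeI (1.1 equiv), Li2CO3, DMF, 40 °C
Reagents that add atoms: iodomethane, CI
Why: Regioselective Williamson methylation, because the weak base ionises only the more acidic hydroxyl para to the formyl group and next to bromine.

Step 4
Reactants: 6 3-bromo-5-hydroxy-4-methoxybenzaldehyde
Product: 7 3-bromo-4-methoxy-5-(methoxymethoxy)benzaldehyde
Conditions: MOMCl, K2CO3, acetone, rt
Reagents that add atoms: chloromethyl methyl ether, COCCl
Why: Standard methoxymethyl protection of the remaining phenol, needed so that ring B offers no competing nucleophile in step 7.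

Step 5
Reactants: 7 3-bromo-4-methoxy-5-(methoxymethoxy)benzaldehyde
Product: 8 4-methoxy-3-(methoxymethoxy)-5-(3-methylbut-2-en-1-yl)benzaldehyde
Conditions: Bu3SnCH2CH=CMe2, Pd(PPh3)4 (5 mol %), DMF, 100 °C
Reagents that add atoms: tributyl(3-methylbut-2-en-1-yl)stannane, CCCC[Sn](CCCC)(CCCC)CC=C(C)C
Why: Stille cross-coupling of the aryl bromide under zerovalent palladium catalysis should deliver the linear prenyl group, and the aldehyde is inert to the allylstannane in the absence of a Lewis acid.

Step 6
Reactants: 8 4-methoxy-3-(methoxymethoxy)-5-(3-methylbut-2-en-1-yl)benzaldehyde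
Product: 9 racemic 2-chloro-1-[4-methoxy-3-(methoxymethoxy)-5-(3-methylbut-2-en-1-yl)phenyl]ethan-1-ol
Conditions: ICH2Cl, MeLi·LiBr, THF, −78 °C; then AcOH, −78 °C
Reagents that add atoms: chloroiodomethane, ClCI
Why: Chloromethyllithium, made by iodine–lithium exchange in the presence of the aldehyde (Barbier mode), adds to the carbonyl and the cold acidic quench traps the chlorohydrin before epoxide closure; the new centre is racemic, which does not matter because step 8 erases it.

Step 7
Reactants: 4 2,6-dihydroxy-4-(methoxymethoxy)-3,5-bis(3-methylbut-2-en-1-yl)benzaldehyde; 9 racemic 2-chloro-1-[4-methoxy-3-(methoxymethoxy)-5-(3-methylbut-2-en-1-yl)phenyl]ethan-1-ol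
Product: 10 racemic 2-{2-chloro-1-[4-methoxy-3-(methoxymethoxy)-5-(3-methylbut-2-en-1-yl)phenyl]ethoxy}-6-hydroxy-4-(methoxymethoxy)-3,5-bis(3-methylbut-2-en-1-yl)benzaldehyde
Conditions: PPh3, DIAD, THF, 0 °C to rt
Reagents that add atoms: none
Why: Mitsunobu etherification of the acidic salicylaldehyde-type phenol with the secondary benzylic alcohol; the two ortho hydroxyls of 4 are equivalent by symmetry, and after the first etherification the remaining one is held by its hydrogen bond to the formyl oxygen, so the monoether should prevail.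

Step 8
Reactants: 10 racemic 2-{2-chloro-1-[4-methoxy-3-(methoxymethoxy)-5-(3-methylbut-2-en-1-yl)phenyl]ethoxy}-6-hydroxy-4-(methoxymethoxy)-3,5-bis(3-methylbut-2-en-1-yl)benzaldehyde
Product: 11 2-hydroxy-6-({1-[4-methoxy-3-(methoxymethoxy)-5-(3-methylbut-2-en-1-yl)phenyl]ethenyl}oxy)-4-(methoxymethoxy)-3,5-bis(3-methylbut-2-en-1-yl)benzaldehyde
Conditions: KOtBu (2.2 equiv), THF, 0 °C to rt
Reagents that add atoms: none
Why: E2 dehydrochlorination of the β-chloro ether, whose only β-hydrogen is the benzylic, oxygen-bearing C–H, should give the aryl 1-arylvinyl ether and remove the racemic centre; the non-enolisable aldehyde and the phenoxide tolerate the base.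

Step 9
Reactants: 11 2-hydroxy-6-({1-[4-methoxy-3-(methoxymethoxy)-5-(3-methylbut-2-en-1-yl)phenyl]ethenyl}oxy)-4-(methoxymethoxy)-3,5-bis(3-methylbut-2-en-1-yl)benzaldehyde
Product: 12 (2S)-5-hydroxy-7-(methoxymethoxy)-2-[4-methoxy-3-(methoxymethoxy)-5-(3-methylbut-2-en-1-yl)phenyl]-6,8-bis(3-methylbut-2-en-1-yl)-2,3-dihydro-4H-chromen-4-one
Conditions: [Rh(cod)2]BF4 (5 mol %), DTBM-SEGPHOS (5.5 mol %, whichever enantiomer leads to the 2S product), 1,2-dichloroethane, 60 °C
Reagents that add atoms: none
Why: Proposed new method: cationic monovalent rhodium inserts into the formyl C–H bond (the adjacent C5 hydroxyl should stabilise the acyl trivalent rhodium hydride against decarbonylation), the tethered C2=C3 enol ether inserts into Rh–H with hydride going to C2 and rhodium to the terminal C3, and C–C reductive elimination from the seven-membered acyl(alkyl)rhodacycle forms the C3–C4 bond. The closest known reaction type is the rhodium/bisphosphine-catalysed enantioselective intramolecular hydroacylation of 1,1-disubstituted alkenes (4-substituted pent-4-enals to 3-substituted cyclopentanones, ortho-(2-substituted allyl)benzaldehydes to 3-substituted tetralones); an aryl 1-arylvinyl ether has not been used as the alkene. Ring C closes in a formal 6-endo-trig mode, the acyl carbon bonding to the terminal alkene carbon. The C2 stereocentre is created when hydride is delivered to one enantioface of the 1,1-disubstituted alkene, the face being selected by the chiral pocket of the bisphosphine on rhodium. The step needs six- over five-membered ring formation, which the substrate secures because the alternative requires a tertiary benzylic alkyl–rhodium and reductive elimination to a quaternary carbon. It also needs chemoselectivity over the three prenyl groups, which are trisubstituted and poorly coordinating, and of which the two on ring A sit meta to the formyl group so that no ring can close onto them.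

Step 10
Reactants: 12 (2S)-5-hydroxy-7-(methoxymethoxy)-2-[4-methoxy-3-(methoxymethoxy)-5-(3-methylbut-2-en-1-yl)phenyl]-6,8-bis(3-methylbut-2-en-1-yl)-2,3-dihydro-4H-chromen-4-one
Product: 15 isoamoritin, via 7-O-methoxymethyl isoamoritin 13 (not isolated), via 3'-O-methoxymethyl isoamoritin 14 (not isolated)
Conditions: 3 M aq. HCl, MeOH, 40 °C
Reagents that add atoms: none
Why: Acid-catalysed acetal exchange with methanol removes both methoxymethyl ethers as dimethoxymethane, and the C2 centre should hold because acid does not trigger the enolate/retro-oxa-Michael ring opening that racemises flavanones in base, while the mild temperature limits chroman formation by the prenyl groups.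

**Compound list**

1 | 2,4,6-trihydroxybenzaldehyde | O=Cc1c(O)cc(O)cc1O | starting material
2 | 2,4,6-trihydroxy-3-(3-methylbut-2-en-1-yl)benzaldehyde | O=Cc1c(O)c(CC=C(C)C)c(O)cc1O | intermediate
3 | 2,4,6-trihydroxy-3,5-bis(3-methylbut-2-en-1-yl)benzaldehyde | O=Cc1c(O)c(CC=C(C)C)c(O)c(CC=C(C)C)c1O | intermediate
4 | 2,6-dihydroxy-4-(methoxymethoxy)-3,5-bis(3-methylbut-2-en-1-yl)benzaldehyde | O=Cc1c(O)c(CC=C(C)C)c(OCOC)c(CC=C(C)C)c1O | intermediate
5 | 3-bromo-4,5-dihydroxybenzaldehyde | O=Cc1cc(O)c(O)c(Br)c1 | starting material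
6 | 3-bromo-5-hydroxy-4-methoxybenzaldehyde | O=Cc1cc(O)c(OC)c(Br)c1 | intermediate
7 | 3-bromo-4-methoxy-5-(methoxymethoxy)benzaldehyde | O=Cc1cc(OCOC)c(OC)c(Br)c1 | intermediate
8 | 4-methoxy-3-(methoxymethoxy)-5-(3-methylbut-2-en-1-yl)benzaldehyde | O=Cc1cc(OCOC)c(OC)c(CC=C(C)C)c1 | intermediate
9 | racemic 2-chloro-1-[4-methoxy-3-(methoxymethoxy)-5-(3-methylbut-2-en-1-yl)phenyl]ethan-1-ol | OC(CCl)c1cc(OCOC)c(OC)c(CC=C(C)C)c1 | intermediate
10 | racemic 2-{2-chloro-1-[4-methoxy-3-(methoxymethoxy)-5-(3-methylbut-2-en-1-yl)phenyl]ethoxy}-6-hydroxy-4-(methoxymethoxy)-3,5-bis(3-methylbut-2-en-1-yl)benzaldehyde | O=Cc1c(O)c(CC=C(C)C)c(OCOC)c(CC=C(C)C)c1OC(CCl)c1cc(OCOC)c(OC)c(CC=C(C)C)c1 | intermediate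
11 | 2-hydroxy-6-({1-[4-methoxy-3-(methoxymethoxy)-5-(3-methylbut-2-en-1-yl)phenyl]ethenyl}oxy)-4-(methoxymethoxy)-3,5-bis(3-methylbut-2-en-1-yl)benzaldehyde | O=Cc1c(O)c(CC=C(C)C)c(OCOC)c(CC=C(C)C)c1OC(=C)c1cc(OCOC)c(OC)c(CC=C(C)C)c1 | intermediate
12 | (2S)-5-hydroxy-7-(methoxymethoxy)-2-[4-methoxy-3-(methoxymethoxy)-5-(3-methylbut-2-en-1-yl)phenyl]-6,8-bis(3-methylbut-2-en-1-yl)-2,3-dihydro-4H-chromen-4-one | COc1c(OCOC)cc([C@@H]2CC(=O)c3c(O)c(CC=C(C)C)c(OCOC)c(CC=C(C)C)c3O2)cc1CC=C(C)C | intermediate
13 | 7-O-methoxymethyl isoamoritin, (2S)-5-hydroxy-2-[3-hydroxy-4-methoxy-5-(3-methylbut-2-en-1-yl)phenyl]-7-(methoxymethoxy)-6,8-bis(3-methylbut-2-en-1-yl)-2,3-dihydro-4H-chromen-4-one | COc1c(O)cc([C@@H]2CC(=O)c3c(O)c(CC=C(C)C)c(OCOC)c(CC=C(C)C)c3O2)cc1CC=C(C)C | intermediate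
14 | 3'-O-methoxymethyl isoamoritin, (2S)-5,7-dihydroxy-2-[4-methoxy-3-(methoxymethoxy)-5-(3-methylbut-2-en-1-yl)phenyl]-6,8-bis(3-methylbut-2-en-1-yl)-2,3-dihydro-4H-chromen-4-one | COc1c(OCOC)cc([C@@H]2CC(=O)c3c(O)c(CC=C(C)C)c(O)c(CC=C(C)C)c3O2)cc1CC=C(C)C | intermediate
15 | isoamoritin, (2S)-5,7-dihydroxy-2-[3-hydroxy-4-methoxy-5-(3-methylbut-2-en-1-yl)phenyl]-6,8-bis(3-methylbut-2-en-1-yl)-2,3-dihydro-4H-chromen-4-one | COc1c(O)cc([C@@H]2CC(=O)c3c(O)c(CC=C(C)C)c(O)c(CC=C(C)C)c3O2)cc1CC=C(C)C | target

**Count**

Total steps: 10. Longest linear sequence: 8 steps (5 to 15 through steps 3 to 10).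

**Steps most likely to fail**

Step 9 (proposed new method). The hindered, electron-rich formyl group may resist C–H insertion or decarbonylate. Closure may turn to the five-membered ketone. Enantioface discrimination at the enol ether may be poor. The fallback sets the stereocentre before ring closure and forms the same bond by acyl-anion alkylation, using known reaction types. It sets out from 9 and 4 and comes back at 12. Dess–Martin oxidation of 9 gives 2-chloro-1-[4-methoxy-3-(methoxymethoxy)-5-(3-methylbut-2-en-1-yl)phenyl]ethan-1-one F1. Asymmetric transfer hydrogenation with RuCl[(R,R)-TsDPEN](p-cymene) in HCO2H/Et3N should give the (1S)-chlorohydrin F2. Mitsunobu etherification of 4 with F2 (PPh3, DIAD, inversion at the benzylic carbon) should give the (1R)-chloro ether F3. NaI in acetone gives the (1R)-iodo ether F4. An N-heterocyclic carbene generated from 3-benzyl-5-(2-hydroxyethyl)-4-methylthiazolium chloride and Cs2CO3 in toluene then converts the formyl group into its Breslow intermediate, which displaces iodide at C3 in a 6-exo-tet closure. The configuration at C2 is retained (the descriptor changes from R to S only because the priorities change), giving 12.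

Step 7. Substitution at the hindered secondary benzylic carbon by a phenol that is itself substituted at both ortho positions may be slow, and the activated alcohol may eliminate instead. The fallback makes the O1–C2 bond at an sp2 carbon by cross-coupling and bypasses steps 6 to 8. It sets out from 8 and 4 and comes back at 11. MeMgBr addition to 8 gives racemic 1-[4-methoxy-3-(methoxymethoxy)-5-(3-methylbut-2-en-1-yl)phenyl]ethan-1-ol F5. Dess–Martin oxidation gives the corresponding acetophenone F6. KN(SiMe3)2 and PhNTf2 give 1-[4-methoxy-3-(methoxymethoxy)-5-(3-methylbut-2-en-1-yl)phenyl]ethenyl trifluoromethanesulfonate F7. Palladium-catalysed C–O coupling of F7 with 4 (Pd2(dba)3, 2-(di-tert-butylphosphino)biphenyl, K3PO4, toluene, 80 °C) should give 11 directly.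

Step 1. O-alkylation, incomplete alkylation and geminal over-alkylation with loss of aromaticity may erode the twofold C-prenylation. The fallback fixes the two positions by halogenation and introduces the prenyl groups by cross-coupling. It sets out from 1 and comes back at 3. Iodination of 1 (I2, NaHCO3, aq. THF) should give 2,4,6-trihydroxy-3,5-diiodobenzaldehyde F8, and twofold Stille coupling of F8 with Bu3SnCH2CH=CMe2 (Pd(PPh3)4, DMF, 90 °C) should give 3.

**Further compounds**

F1 | step 9 | 2-chloro-1-[4-methoxy-3-(methoxymethoxy)-5-(3-methylbut-2-en-1-yl)phenyl]ethan-1-one | O=C(CCl)c1cc(OCOC)c(OC)c(CC=C(C)C)c1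
F2 | step 9 | (1S)-2-chloro-1-[4-methoxy-3-(methoxymethoxy)-5-(3-methylbut-2-en-1-yl)phenyl]ethan-1-ol | O[C@H](CCl)c1cc(OCOC)c(OC)c(CC=C(C)C)c1
F3 | step 9 | 2-{(1R)-2-chloro-1-[4-methoxy-3-(methoxymethoxy)-5-(3-methylbut-2-en-1-yl)phenyl]ethoxy}-6-hydroxy-4-(methoxymethoxy)-3,5-bis(3-methylbut-2-en-1-yl)benzaldehyde | O=Cc1c(O)c(CC=C(C)C)c(OCOC)c(CC=C(C)C)c1O[C@@H](CCl)c1cc(OCOC)c(OC)c(CC=C(C)C)c1
F4 | step 9 | 2-hydroxy-6-{(1R)-2-iodo-1-[4-methoxy-3-(methoxymethoxy)-5-(3-methylbut-2-en-1-yl)phenyl]ethoxy}-4-(methoxymethoxy)-3,5-bis(3-methylbut-2-en-1-yl)benzaldehyde | O=Cc1c(O)c(CC=C(C)C)c(OCOC)c(CC=C(C)C)c1O[C@@H](CI)c1cc(OCOC)c(OC)c(CC=C(C)C)c1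
F5 | step 7 | racemic 1-[4-methoxy-3-(methoxymethoxy)-5-(3-methylbut-2-en-1-yl)phenyl]ethan-1-ol | CC(O)c1cc(OCOC)c(OC)c(CC=C(C)C)c1
F6 | step 7 | 1-[4-methoxy-3-(methoxymethoxy)-5-(3-methylbut-2-en-1-yl)phenyl]ethan-1-one | CC(=O)c1cc(OCOC)c(OC)c(CC=C(C)C)c1
F7 | step 7 | 1-[4-methoxy-3-(methoxymethoxy)-5-(3-methylbut-2-en-1-yl)phenyl]ethenyl trifluoromethanesulfonate | C=C(OS(=O)(=O)C(F)(F)F)c1cc(OCOC)c(OC)c(CC=C(C)C)c1
F8 | step 1 | 2,4,6-trihydroxy-3,5-diiodobenzaldehyde | O=Cc1c(O)c(I)c(O)c(I)c1O
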